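The data come from a simulation with constants of no real substance; scatter was added.

A straight product line tempts me to call a slow addition harmless, but dusk, dawn, winter and midnight share [reagent] = 0.025 M, so they are silent on its order.

| setting | dusk | dawn | winter | midnight | green | teal | ochre | violet | red |
|---|---|---|---|---|---|---|---|---|---|
| starting material | 0.0050 M | 0.0050 M | 0.0050 M | 0.010 M | 0.0050 M | 0.0050 M | 0.0050 M (fed, over 80 s) | 0.0050 M | 0.0050 M (in portions, 4, over 80 s) |
| reagent | 0.025 M | 0.025 M | 0.025 M | 0.025 M | 0.0250 M (fed, over 8.0 s) | 0.0250 M | 0.0250 M | 0.0250 M (fed, over 80 s) | 0.0250 M |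
| free catalyst | 2.7 µM | 1.8 µM | 4.1 µM | 2.7 µM | 2.7 µM | 2.7 µM | 2.7 µM | 2.7 µM | 2.7 µM |
| remark | run made earlier | run made earlier | run made earlier | run made earlier | all else is in the flask from the start; the feed brings no volume worth counting | everything together at the start | all else is in the flask from the start; the feed brings no volume worth counting | all else is in the flask from the start; the feed brings no volume worth counting | first portion at the start, last at 80 s |
| time |  |  |  |  | 2.0 min | 2.0 min | 2.0 min | 2.0 min | 2.0 min |

| run | time / s | product / % | starting material / % |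
|---|---|---|---|
| dusk | 10.0 | 9.2 | 93.3 |
| dusk | 12.0 | 11.0 | 90.8 |
| dusk | 20.0 | 16.7 | 84.0 |
| dusk | 30.0 | 22.6 | 76.1 |
| dusk | 40.0 | 30.2 | 69.2 |
| dusk | 60.0 | 45.8 | 53.1 |
| dusk | 80.0 | 60.9 | 41.7 |
| dawn | 10.0 | 6.0 | 95.1 |
| dawn | 15.0 | 7.8 | 92.4 |
| dawn | 25.0 | 13.4 | 86.8 |
| dawn | 40.0 | 19.1 | 78.1 |
| dawn | 60.0 | 33.4 | 68.2 |
| dawn | 80.0 | 41.6 | 60.7 |
| dawn | 90.0 | 45.3 | 55.4 |
| winter | 15.0 | 18.1 | 81.3 |
| winter | 30.0 | 34.0 | 63.8 |
| winter | 40.0 | 46.4 | 54.8 |
| winter | 60.0 | 67.9 | 34.9 |
| winter | 80.0 | 81.3 | 19.0 |
| winter | 90.0 | 89.2 | 10.8 |
| midnight | 10.0 | 3.9 | 92.9 |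
| midnight | 15.0 | 4.5 | 94.7 |
| midnight | 25.0 | 8.4 | 88.9 |
| midnight | 50.0 | 20.2 | 79.3 |
| midnight | 90.0 | 36.1 | 65.3 |

(standard deviation of a reading: 1 percentage point)

- candidate steps: starting material + free catalyst <-> catalyst intermediate A; reagent + catalyst intermediate A <-> catalyst intermediate B; catalyst intermediate B -> by-product + catalyst intermediate C; catalyst intermediate C <-> catalyst intermediate D; catalyst intermediate D -> free catalyst + product

- the best flask by amount of product, in percent of the starting material charged; "all alike" if 1.5 percentage points covers them all (green / teal / ochre / violet / red / all alike)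
- amount of product at the end, in percent of the starting material charged, green
- amount of product at the end, in percent of the starting material charged, teal
- amount of product at the end, in percent of the starting material charged, ochre
- amount of product at the end, in percent of the starting material charged, violet
- amount of product at the end, in percent of the starting material charged, red

To whoever takes over: each flask is charged with starting material, the limiting reagent, with reagent and free catalyst, and in the dusk run product climbs close to a straight line. Dusk gives 60.9% product at 80.0 s, so I carry 131 s as the clearance time, the time the whole charge takes at a run's straight-line rate. At fixed charges it should scale inversely with catalyst. Winter reads 88.4 s at 60.0 s against 86.5 s scaled from dusk.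

At 2.7 µM, the 2.0 min allowed is shorter than the clearance time, so my straight-line estimate is 91.6% product. Expect starting material still in the flask when you come. Do not stretch an addition: there is no spare time, and the reagent's effect is unmeasured.

The forecast picks teal, with green 79%, teal 81.5%, ochre 78%, violet 62% and red 79%, and it says of violet: “Slow reagent feed then costs heavily”. These are its figures, not my estimate.

    starting material + free catalyst ⇌ catalyst intermediate A (K = 3500 L mol⁻¹, k = 35900 L mol⁻¹ s⁻¹)
    reagent + catalyst intermediate A ⇌ catalyst intermediate B (K = 18.2 L mol⁻¹, k = 26000 L mol⁻¹ s⁻¹)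
    catalyst intermediate B → by-product + catalyst intermediate C (k = 59.8 s⁻¹)
    catalyst intermediate C ⇌ catalyst intermediate D (K = 0.643, k = 3460 s⁻¹)
    catalyst intermediate D → free catalyst + product (k = 618 s⁻¹)

The flasks give green 79.8%, teal 81.5%, ochre 71.1%, violet 62.5% and red 72.1%, so teal leads, while ochre falls below the forecast, as does red. Violet's product corresponds to a clearance time of 192 s against 131 s. Its mean [reagent] over the first 80 s is 0.0119 M, against 0.0235 M in teal. The teal–violet gap of 19 percentage points shrinks to 0.11 points once catalyst intermediate B cannot fall back to reagent and catalyst intermediate A.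

In the neighbour of violet with 1.6 × 10⁻⁶ M free catalyst, the clearance time scales to 222 s, and violet's stretched value scales to 324 s, which predicts 37.0% product. That flask gives 39.0%.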